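Ring A of the flavonol is treated as a folded polyketide: chromenone C4a, C5, C6, C7, C8 and C8a, with oxygen on C5, C7 and C8a and the acyl carbon C4 on C4a, are carried as a 4-hydroxy-2-pyrone. In one operation magnesium methoxide opens this lactone and the released triketo ester closes by Claisen condensation (bond C4a–C5) to the phloroglucinol ring, completing the chalcone. The precursor is a triacetic lactone whose 6-methyl carbon is acylated by the cinnamoyl unit grown from C4 of an enantiopure trans-2-aryl-3-(silyloxymethyl)-2,3-dihydrobenzofuran, itself assembled by asymmetric carbene C–H insertion and carboxylate-directed C–H olefination.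

Key step: step 13

Assumption: the sense of induction of the (S)-tert-leucinate dirhodium catalyst in step 7 is taken to be that usual for 2-(benzyloxy)phenyl diazoacetates (2R product); should this substrate respond in the opposite sense, the (R)-catalyst is used with no other change.

Shorthand in the step lines (full names in the compound list): Ar = 4-(benzyloxy)-3-methoxyphenyl; Q = (2R,3S)-7-(benzyloxy)-2-Ar-3-{[tert-butyl(diphenyl)silyl]oxymethyl}-2,3-dihydro-1-benzofuran-4-yl.

Step 1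
Reactants: 1 2,3-dihydroxybenzaldehyde
Product: 2 3-(benzyloxy)-2-hydroxybenzaldehyde
Conditions: NaH (2.2 equiv), DMSO, rt; BnBr (1.0 equiv), rt; aq. HCl
Reagents that add atoms: benzyl bromide, BrCc1ccccc1
Why: Williamson etherification of the dianion, in which the 3-phenoxide, not conjugated to the formyl group, is the more nucleophilic oxygen and should take up the single equivalent of benzyl bromide.

Step 2
Reactants: 2 3-(benzyloxy)-2-hydroxybenzaldehyde; 3 [4-(benzyloxy)-3-methoxyphenyl]methanol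
Product: 4 3-(benzyloxy)-2-(Ar-methoxy)benzaldehyde
Conditions: PPh3, DIAD, THF, 0 °C to rt
Reagents that add atoms: none
Why: Mitsunobu etherification of an acidic salicylaldehyde-type phenol with a primary benzylic alcohol, run under neutral conditions that leave the aldehyde untouched.

Step 3
Reactants: 4 3-(benzyloxy)-2-(Ar-methoxy)benzaldehyde
Product: 5 racemic 1-[3-(benzyloxy)-2-(Ar-methoxy)phenyl]-2,2,2-trichloroethanol
Conditions: CHCl3, DBU, rt
Reagents that add atoms: chloroform, ClC(Cl)Cl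
Why: Base-mediated addition of the trichloromethyl anion to an aromatic aldehyde (first stage of a Jocic homologation); the carbinol centre forms as a racemate and is removed in step 4.

Step 4
Reactants: 5 racemic 1-[3-(benzyloxy)-2-(Ar-methoxy)phenyl]-2,2,2-trichloroethanol
Product: 8 2-[3-(benzyloxy)-2-(Ar-methoxy)phenyl]acetic acid, via gem-dichloroepoxide 6 (not isolated), via arylacetyl chloride 7 (not isolated)
Conditions: NaBH4, NaOH, t-BuOH, 55 °C; aq. HCl (pH 3, 0 °C)
Reagents that add atoms: sodium hydroxide, [Na+].[OH-]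
Why: Reductive Jocic reaction, in which the alkoxide closes to the dichloroepoxide, borohydride opens it at the benzylic carbon and the acid chloride so formed is hydrolysed, all in base so that the acid-labile 4-alkoxybenzyl aryl ether is spared.

Step 5
Reactants: 8 2-[3-(benzyloxy)-2-(Ar-methoxy)phenyl]acetic acid
Product: 9 methyl 2-[3-(benzyloxy)-2-(Ar-methoxy)phenyl]acetate
Conditions: MeI, K2CO3, DMF, rt
Reagents that add atoms: iodomethane, CI
Why: SN2 O-methylation of the carboxylate, which needs no acid.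

Step 6
Reactants: 9 methyl 2-[3-(benzyloxy)-2-(Ar-methoxy)phenyl]acetate
Product: 10 methyl 2-[3-(benzyloxy)-2-(Ar-methoxy)phenyl]-2-diazoacetate
Conditions: 4-acetamidobenzenesulfonyl azide, DBU, MeCN, 0 °C to rt
Reagents that add atoms: 4-acetamidobenzenesulfonyl azide, CC(=O)Nc1ccc(cc1)S(=O)(=O)N=[N+]=[N-]
Why: Regitz diazo transfer to the benzylic, ester-activated methylene, the standard entry to aryldiazoacetates.

Step 7
Reactants: 10 methyl 2-[3-(benzyloxy)-2-(Ar-methoxy)phenyl]-2-diazoacetate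
Product: 11 methyl (2R,3S)-7-(benzyloxy)-2-Ar-2,3-dihydro-1-benzofuran-3-carboxylate (cis)
Conditions: dirhodium tetrakis[N-phthaloyl-(S)-tert-leucinate] (1 mol%), toluene, −60 °C
Reagents that add atoms: none
Why: Intramolecular 1,5 C–H insertion of the donor/acceptor rhodium carbene into the ether-activated benzylic C–H bond, where the chiral carboxylate pocket should select one enantiotopic hydrogen (C2 set as R) and the concerted insertion should deliver the cis ester (C3 S).

Step 8
Reactants: 11 methyl (2R,3S)-7-(benzyloxy)-2-Ar-2,3-dihydro-1-benzofuran-3-carboxylate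
Product: 13 (2R,3R)-7-(benzyloxy)-2-Ar-2,3-dihydro-1-benzofuran-3-carboxylic acid, via trans methyl ester 12 (not isolated)
Conditions: NaOMe (cat.), MeOH, rt; then aq. NaOH, 40 °C; aq. HCl
Reagents that add atoms: sodium hydroxide, [Na+].[OH-]
Why: Base epimerisation of the doubly activated C3 to the thermodynamically preferred trans ester (C3 now R) followed by saponification, with C2 untouched because ring opening by β-elimination is the reverse of a disfavoured 5-endo-trig closure.

Step 9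
Reactants: 13 (2R,3R)-7-(benzyloxy)-2-Ar-2,3-dihydro-1-benzofuran-3-carboxylic acid; 14 methyl acrylate
Product: 15 (2R,3R)-7-(benzyloxy)-2-Ar-4-[(E)-3-methoxy-3-oxoprop-1-enyl]-2,3-dihydro-1-benzofuran-3-carboxylic acid
Conditions: Pd(OAc)2 (5 mol%), N-acetyl-L-isoleucine (10 mol%), KHCO3 (2 equiv), O2 (1 atm), t-AmylOH, 85 °C; aq. HCl
Reagents that add atoms: none
Why: Carboxylate-directed ortho C–H olefination with divalent palladium and an amino acid ligand (Fujiwara–Moritani type oxidative Heck reaction), in which the six-membered palladacycle can form only at C4 because the other ortho position, C7a, is substituted, and β-hydride elimination gives the E-enoate.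

Step 10
Reactants: 15 (2R,3R)-7-(benzyloxy)-2-Ar-4-[(E)-3-methoxy-3-oxoprop-1-enyl]-2,3-dihydro-1-benzofuran-3-carboxylic acid
Product: 16 methyl (E)-3-[(2R,3S)-7-(benzyloxy)-2-Ar-3-(hydroxymethyl)-2,3-dihydro-1-benzofuran-4-yl]prop-2-enoate
Conditions: BH3·THF, THF, 0 °C to rt; MeOH, then aq. work-up
Reagents that add atoms: none
Why: Chemoselective borane reduction of a carboxylic acid through its acyloxyborane, which is much faster than attack on the ester or on the electron-poor conjugated alkene; the C3 descriptor changes from R to S only through CIP ranking, not through any change in space.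

Step 11
Reactants: 16 methyl (E)-3-[(2R,3S)-7-(benzyloxy)-2-Ar-3-(hydroxymethyl)-2,3-dihydro-1-benzofuran-4-yl]prop-2-enoate
Product: 17 methyl (E)-3-Q-prop-2-enoate
Conditions: TBDPSCl, imidazole, DMF, rt
Reagents that add atoms: tert-butyl(chloro)diphenylsilane, CC(C)(C)[Si](Cl)(c1ccccc1)c1ccccc1
Why: Silylation of the primary alcohol without strong base, so that no alkoxide can add 6-exo to the neighbouring enoate; the robust silyl ether then blocks that oxa-Michael pathway through steps 12 to 15.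

Step 12
Reactants: 17 methyl (E)-3-Q-prop-2-enoate; 18 4-hydroxy-6-methylpyran-2-one
Product: 19 6-[(E)-2-oxo-4-Q-but-3-enyl]-4-hydroxypyran-2-one
Conditions: 18 (3 equiv), LiN(iPr)2 (6.3 equiv), THF/DMPU, −78 to −20 °C; then 17, −78 to 0 °C; aq. HCl
Reagents that add atoms: none
Why: Claisen-type acylation of the pyrone dianion at its 6-methyl carbon, the last-formed and most nucleophilic site, where the hard lithium dienolate should attack the ester carbonyl and not the hindered β-carbon, and excess dianion absorbs the proton of the more acidic product.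

Step 13
Reactants: 19 6-[(E)-2-oxo-4-Q-but-3-enyl]-4-hydroxypyran-2-one
Product: 21 (E)-3-Q-1-(2,4,6-trihydroxyphenyl)prop-2-en-1-one, via triketo ester 20 (not isolated)
Conditions: Mg(OMe)2 (8 equiv), MeOH, reflux; cold 1 M HCl
Reagents that add atoms: none
Why: Magnesium-bound methoxide adds to the lactone carbonyl of the 4-hydroxy-2-pyrone and opens it to the magnesium chelate of triketo ester 20, whose central methylene (future C4a, flanked by the cinnamoyl ketone and the next ketone) attacks the ester carbonyl (future C5); loss of methoxide and threefold enolisation then give the benzene ring, so that 19 is isomerised to 21 without gain or loss of atoms. The closest known reaction type is the magnesium methoxide rearrangement of 6-(2-oxoalkyl)-4-hydroxy-2-pyrones to acylphloroglucinols, that is the Claisen (Dieckmann-type) cyclisation of a 3,5,7-triketo ester. Ring A is closed in a 6-(enolendo)-exo-trig mode, with the chelated enolate carbon as nucleophile and the ester carbonyl, exocyclic to the new ring, as electrophile. No stereocentre is created, and C2 and C3 of the dihydrobenzofuran lie far from every acidic site and should keep their configuration. The step needs Claisen closure to win over aldol closure (ester-side methylene onto the cinnamoyl carbonyl, which would give a resorcylate) and over conjugate addition to the enone: chelation of the 1,3-dicarbonyl units by magnesium makes the central methylene the nucleophile and ties up the cinnamoyl carbonyl as a poorly electrophilic conjugated enolate, so that the ester is the only free acceptor. The silyl ether keeps the C3 oxygen from adding to the enone, and any flavanone formed from 21 on work-up is drawn back into the chalcone series in step 14.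

Step 14
Reactants: 21 (E)-3-Q-1-(2,4,6-trihydroxyphenyl)prop-2-en-1-one
Product: 22 (E)-1-[2,4-bis(benzyloxy)-6-hydroxyphenyl]-3-Q-prop-2-en-1-one
Conditions: BnBr (2.3 equiv), K2CO3, DMF, rt to 50 °C
Reagents that add atoms: benzyl bromide, BrCc1ccccc1
Why: Williamson benzylation of the two more acidic phenols, the one hydrogen-bonded to the ketone staying free, while any flavanone present reopens under carbonate to the chalcone phenoxide, so the material should funnel to the 2-hydroxy-4,6-bis(benzyloxy) chalcone.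

Step 15
Reactants: 22 (E)-1-[2,4-bis(benzyloxy)-6-hydroxyphenyl]-3-Q-prop-2-en-1-one
Product: 24 5,7-bis(benzyloxy)-2-Q-chromen-4-one, via flavanone 23 (not isolated)
Conditions: I2 (10 mol%), DMSO, 120 °C
Reagents that add atoms: none
Why: Iodine-catalysed oxidative cyclisation of a 2-hydroxychalcone, that is 6-endo-trig oxa-Michael closure to the flavanone, α-iodination and loss of HI, with DMSO reoxidising iodide; the transient chromanone C2 centre disappears on dehydrogenation.

Step 16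
Reactants: 24 5,7-bis(benzyloxy)-2-Q-chromen-4-one
Product: 26 5,7-bis(benzyloxy)-3-hydroxy-2-Q-chromen-4-one, via flavone 2,3-epoxide 25 (not isolated)
Conditions: DMDO, acetone/CH2Cl2, 0 °C; then p-TsOH (cat.), CH2Cl2, rt
Reagents that add atoms: dimethyldioxirane, CC1(C)OO1
Why: Dioxirane epoxidation of the chromenone C2–C3 double bond followed by acid opening at C2 and loss of the C3 proton gives the 3-hydroxyflavone, while at 0 °C the benzylic ether C–H bonds should react far more slowly than the alkene.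

Step 17
Reactants: 26 5,7-bis(benzyloxy)-3-hydroxy-2-Q-chromen-4-one
Product: 27 5,7-bis(benzyloxy)-2-[(2R,3S)-7-(benzyloxy)-2-Ar-3-(hydroxymethyl)-2,3-dihydro-1-benzofuran-4-yl]-3-hydroxychromen-4-one
Conditions: Bu4NF, AcOH, THF, rt
Reagents that add atoms: none
Why: Fluoride-driven cleavage of the Si–O bond (desilylation), buffered with acetic acid so that the flavonol does not stand as its phenoxide.

Step 18
Reactants: 27 5,7-bis(benzyloxy)-2-[(2R,3S)-7-(benzyloxy)-2-Ar-3-(hydroxymethyl)-2,3-dihydro-1-benzofuran-4-yl]-3-hydroxychromen-4-one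
Product: 28 3,5,7-trihydroxy-2-[(2R,3S)-7-hydroxy-2-(4-hydroxy-3-methoxyphenyl)-3-(hydroxymethyl)-2,3-dihydro-1-benzofuran-4-yl]chromen-4-one (target, CNP0195987.1)
Conditions: H2 (1 atm), 10% Pd/C, EtOAc/MeOH, rt
Reagents that add atoms: none
Why: Catalytic hydrogenolysis of the four benzyl aryl ethers, which at 1 atm and room temperature should leave the cyclic benzylic C2–O bond of the dihydrobenzofuran and the chromenone double bond intact.

Compound list
1 | 2,3-dihydroxybenzaldehyde | O=Cc1cccc(O)c1O | starting material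
2 | 3-(benzyloxy)-2-hydroxybenzaldehyde | O=Cc1cccc(OCc2ccccc2)c1O | intermediate
3 | [4-(benzyloxy)-3-methoxyphenyl]methanol | COc1cc(CO)ccc1OCc1ccccc1 | starting material
4 | 3-(benzyloxy)-2-{[4-(benzyloxy)-3-methoxyphenyl]methoxy}benzaldehyde | COc1cc(COc2c(C=O)cccc2OCc2ccccc2)ccc1OCc1ccccc1 | intermediate
5 | racemic 1-[3-(benzyloxy)-2-{[4-(benzyloxy)-3-methoxyphenyl]methoxy}phenyl]-2,2,2-trichloroethanol | COc1cc(COc2c(C(O)C(Cl)(Cl)Cl)cccc2OCc2ccccc2)ccc1OCc1ccccc1 | intermediate
6 | 3-[3-(benzyloxy)-2-{[4-(benzyloxy)-3-methoxyphenyl]methoxy}phenyl]-2,2-dichlorooxirane (racemic, not isolated) | COc1cc(COc2c(C3OC3(Cl)Cl)cccc2OCc2ccccc2)ccc1OCc1ccccc1 | intermediate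
7 | 2-[3-(benzyloxy)-2-{[4-(benzyloxy)-3-methoxyphenyl]methoxy}phenyl]acetyl chloride (not isolated) | COc1cc(COc2c(CC(=O)Cl)cccc2OCc2ccccc2)ccc1OCc1ccccc1 | intermediate
8 | 2-[3-(benzyloxy)-2-{[4-(benzyloxy)-3-methoxyphenyl]methoxy}phenyl]acetic acid | COc1cc(COc2c(CC(=O)O)cccc2OCc2ccccc2)ccc1OCc1ccccc1 | intermediate
9 | methyl 2-[3-(benzyloxy)-2-{[4-(benzyloxy)-3-methoxyphenyl]methoxy}phenyl]acetate | COc1cc(COc2c(CC(=O)OC)cccc2OCc2ccccc2)ccc1OCc1ccccc1 | intermediate
10 | methyl 2-[3-(benzyloxy)-2-{[4-(benzyloxy)-3-methoxyphenyl]methoxy}phenyl]-2-diazoacetate | COc1cc(COc2c(C(=[N+]=[N-])C(=O)OC)cccc2OCc2ccccc2)ccc1OCc1ccccc1 | intermediate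
11 | methyl (2R,3S)-7-(benzyloxy)-2-[4-(benzyloxy)-3-methoxyphenyl]-2,3-dihydro-1-benzofuran-3-carboxylate (cis) | COc1cc([C@@H]2Oc3c(OCc4ccccc4)cccc3[C@@H]2C(=O)OC)ccc1OCc1ccccc1 | intermediate
12 | methyl (2R,3R)-7-(benzyloxy)-2-[4-(benzyloxy)-3-methoxyphenyl]-2,3-dihydro-1-benzofuran-3-carboxylate (trans, not isolated) | COc1cc([C@@H]2Oc3c(OCc4ccccc4)cccc3[C@H]2C(=O)OC)ccc1OCc1ccccc1 | intermediate
13 | (2R,3R)-7-(benzyloxy)-2-[4-(benzyloxy)-3-methoxyphenyl]-2,3-dihydro-1-benzofuran-3-carboxylic acid (trans) | COc1cc([C@@H]2Oc3c(OCc4ccccc4)cccc3[C@H]2C(=O)O)ccc1OCc1ccccc1 | intermediate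
14 | methyl acrylate (methyl prop-2-enoate) | C=CC(=O)OC | starting material
15 | (2R,3R)-7-(benzyloxy)-2-[4-(benzyloxy)-3-methoxyphenyl]-4-[(E)-3-methoxy-3-oxoprop-1-enyl]-2,3-dihydro-1-benzofuran-3-carboxylic acid | COc1cc([C@@H]2Oc3c(OCc4ccccc4)ccc(/C=C/C(=O)OC)c3[C@H]2C(=O)O)ccc1OCc1ccccc1 | intermediate
16 | methyl (E)-3-[(2R,3S)-7-(benzyloxy)-2-[4-(benzyloxy)-3-methoxyphenyl]-3-(hydroxymethyl)-2,3-dihydro-1-benzofuran-4-yl]prop-2-enoate | COc1cc([C@@H]2Oc3c(OCc4ccccc4)ccc(/C=C/C(=O)OC)c3[C@H]2CO)ccc1OCc1ccccc1 | intermediate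
17 | methyl (E)-3-[(2R,3S)-7-(benzyloxy)-2-[4-(benzyloxy)-3-methoxyphenyl]-3-{[tert-butyl(diphenyl)silyl]oxymethyl}-2,3-dihydro-1-benzofuran-4-yl]prop-2-enoate | COc1cc([C@@H]2Oc3c(OCc4ccccc4)ccc(/C=C/C(=O)OC)c3[C@H]2CO[Si](c4ccccc4)(c4ccccc4)C(C)(C)C)ccc1OCc1ccccc1 | intermediate
18 | 4-hydroxy-6-methylpyran-2-one (triacetic lactone) | Cc1cc(O)cc(=O)o1 | starting material
19 | 6-{(E)-4-[(2R,3S)-7-(benzyloxy)-2-[4-(benzyloxy)-3-methoxyphenyl]-3-{[tert-butyl(diphenyl)silyl]oxymethyl}-2,3-dihydro-1-benzofuran-4-yl]-2-oxobut-3-enyl}-4-hydroxypyran-2-one | COc1cc([C@@H]2Oc3c(OCc4ccccc4)ccc(/C=C/C(=O)Cc4cc(O)cc(=O)o4)c3[C@H]2CO[Si](c4ccccc4)(c4ccccc4)C(C)(C)C)ccc1OCc1ccccc1 | intermediate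
20 | methyl (E)-9-[(2R,3S)-7-(benzyloxy)-2-[4-(benzyloxy)-3-methoxyphenyl]-3-{[tert-butyl(diphenyl)silyl]oxymethyl}-2,3-dihydro-1-benzofuran-4-yl]-3,5,7-trioxonon-8-enoate (present as its magnesium chelate, not isolated) | COc1cc([C@@H]2Oc3c(OCc4ccccc4)ccc(/C=C/C(=O)CC(=O)CC(=O)CC(=O)OC)c3[C@H]2CO[Si](c4ccccc4)(c4ccccc4)C(C)(C)C)ccc1OCc1ccccc1 | intermediate
21 | (E)-3-[(2R,3S)-7-(benzyloxy)-2-[4-(benzyloxy)-3-methoxyphenyl]-3-{[tert-butyl(diphenyl)silyl]oxymethyl}-2,3-dihydro-1-benzofuran-4-yl]-1-(2,4,6-trihydroxyphenyl)prop-2-en-1-one | COc1cc([C@@H]2Oc3c(OCc4ccccc4)ccc(/C=C/C(=O)c4c(O)cc(O)cc4O)c3[C@H]2CO[Si](c4ccccc4)(c4ccccc4)C(C)(C)C)ccc1OCc1ccccc1 | intermediate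
22 | (E)-1-[2,4-bis(benzyloxy)-6-hydroxyphenyl]-3-[(2R,3S)-7-(benzyloxy)-2-[4-(benzyloxy)-3-methoxyphenyl]-3-{[tert-butyl(diphenyl)silyl]oxymethyl}-2,3-dihydro-1-benzofuran-4-yl]prop-2-en-1-one | COc1cc([C@@H]2Oc3c(OCc4ccccc4)ccc(/C=C/C(=O)c4c(O)cc(OCc5ccccc5)cc4OCc4ccccc4)c3[C@H]2CO[Si](c4ccccc4)(c4ccccc4)C(C)(C)C)ccc1OCc1ccccc1 | intermediate
23 | 5,7-bis(benzyloxy)-2-[(2R,3S)-7-(benzyloxy)-2-[4-(benzyloxy)-3-methoxyphenyl]-3-{[tert-butyl(diphenyl)silyl]oxymethyl}-2,3-dihydro-1-benzofuran-4-yl]-2,3-dihydrochromen-4-one (both epimers at chromanone C2, not isolated) | COc1cc([C@@H]2Oc3c(OCc4ccccc4)ccc(C4CC(=O)c5c(OCc6ccccc6)cc(OCc6ccccc6)cc5O4)c3[C@H]2CO[Si](c4ccccc4)(c4ccccc4)C(C)(C)C)ccc1OCc1ccccc1 | intermediate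
24 | 5,7-bis(benzyloxy)-2-[(2R,3S)-7-(benzyloxy)-2-[4-(benzyloxy)-3-methoxyphenyl]-3-{[tert-butyl(diphenyl)silyl]oxymethyl}-2,3-dihydro-1-benzofuran-4-yl]chromen-4-one | COc1cc([C@@H]2Oc3c(OCc4ccccc4)ccc(-c4cc(=O)c5c(OCc6ccccc6)cc(OCc6ccccc6)cc5o4)c3[C@H]2CO[Si](c4ccccc4)(c4ccccc4)C(C)(C)C)ccc1OCc1ccccc1 | intermediate
25 | 5,7-bis(benzyloxy)-2,3-epoxy-2-[(2R,3S)-7-(benzyloxy)-2-[4-(benzyloxy)-3-methoxyphenyl]-3-{[tert-butyl(diphenyl)silyl]oxymethyl}-2,3-dihydro-1-benzofuran-4-yl]-2,3-dihydrochromen-4-one (epoxide diastereomers, not isolated) | COc1cc([C@@H]2Oc3c(OCc4ccccc4)ccc(C45OC4C(=O)c4c(OCc6ccccc6)cc(OCc6ccccc6)cc4O5)c3[C@H]2CO[Si](c4ccccc4)(c4ccccc4)C(C)(C)C)ccc1OCc1ccccc1 | intermediate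
26 | 5,7-bis(benzyloxy)-2-[(2R,3S)-7-(benzyloxy)-2-[4-(benzyloxy)-3-methoxyphenyl]-3-{[tert-butyl(diphenyl)silyl]oxymethyl}-2,3-dihydro-1-benzofuran-4-yl]-3-hydroxychromen-4-one | COc1cc([C@@H]2Oc3c(OCc4ccccc4)ccc(-c4oc5cc(OCc6ccccc6)cc(OCc6ccccc6)c5c(=O)c4O)c3[C@H]2CO[Si](c4ccccc4)(c4ccccc4)C(C)(C)C)ccc1OCc1ccccc1 | intermediate
27 | 5,7-bis(benzyloxy)-2-[(2R,3S)-7-(benzyloxy)-2-[4-(benzyloxy)-3-methoxyphenyl]-3-(hydroxymethyl)-2,3-dihydro-1-benzofuran-4-yl]-3-hydroxychromen-4-one | COc1cc([C@@H]2Oc3c(OCc4ccccc4)ccc(-c4oc5cc(OCc6ccccc6)cc(OCc6ccccc6)c5c(=O)c4O)c3[C@H]2CO)ccc1OCc1ccccc1 | intermediate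
28 | 3,5,7-trihydroxy-2-[(2R,3S)-7-hydroxy-2-(4-hydroxy-3-methoxyphenyl)-3-(hydroxymethyl)-2,3-dihydro-1-benzofuran-4-yl]chromen-4-one | COc1cc([C@@H]2Oc3c(O)ccc(-c4oc5cc(O)cc(O)c5c(=O)c4O)c3[C@H]2CO)ccc1O | target

Total step count: 18.
Longest linear sequence: 18 steps (1 to 28); compounds 3, 14 and 18 are purchased and enter directly.

Steps most likely to fail

Step 13. The opened chain may close in the aldol mode, or an enolate or methoxide may add to the enone before the Claisen closure, or the lactone may open only sluggishly with the conjugated side chain in place. The fallback sets out from 17 and comes back at 22, so that ring A is brought in ready-made and not folded. Lemieux–Johnson cleavage of the enoate double bond of 17 (OsO4 cat., NaIO4, 2,6-lutidine, dioxane/H2O, rt) should give (2R,3S)-7-(benzyloxy)-2-[4-(benzyloxy)-3-methoxyphenyl]-3-{[tert-butyl(diphenyl)silyl]oxymethyl}-2,3-dihydro-1-benzofuran-4-carbaldehyde F1. Claisen–Schmidt condensation of this aldehyde with commercially available 1-[2,4-bis(benzyloxy)-6-hydroxyphenyl]ethanone (KOH, EtOH/THF, rt) should then give chalcone 22, from which steps 15 to 18 follow unchanged.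

Step 12. The dianion may add in conjugate fashion to the enoate, or proton transfer from the more acidic product may quench the dianion and stall the acylation. The fallback sets out from 17 and comes back at 19. Ester 17 is converted with MeNHOMe·HCl and iPrMgCl (THF, −20 °C) into (E)-3-[(2R,3S)-7-(benzyloxy)-2-[4-(benzyloxy)-3-methoxyphenyl]-3-{[tert-butyl(diphenyl)silyl]oxymethyl}-2,3-dihydro-1-benzofuran-4-yl]-N-methoxy-N-methylprop-2-enamide F2. This amide should acylate the dianion of 18 (LiN(iPr)2, THF/DMPU, −78 to 0 °C) through a chelated tetrahedral adduct that holds until work-up, which removes both the proton-transfer quench and the need for a large excess of dianion, and gives 19 on acidification.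

Step 7. Discrimination between the two enantiotopic benzylic hydrogens may be insufficient, or the carbene may be diverted into addition to the electron-rich benzyl ring. The fallback sets out from 10 and comes back at 13, replacing catalyst control by resolution.
- Insertion with achiral Rh2(OAc)4 (CH2Cl2, rt) should give racemic methyl 7-(benzyloxy)-2-[4-(benzyloxy)-3-methoxyphenyl]-2,3-dihydro-1-benzofuran-3-carboxylate F3 as a cis/trans mixture.
- NaOMe in MeOH followed by aq. NaOH should give racemic trans-7-(benzyloxy)-2-[4-(benzyloxy)-3-methoxyphenyl]-2,3-dihydro-1-benzofuran-3-carboxylic acid F4.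
- Activation as the pivaloyl mixed anhydride (PivCl, Et3N, THF, −20 °C) and reaction with lithiated (4S)-4-benzyl-1,3-oxazolidin-2-one should give two diastereomeric imides, separable by chromatography: (4S)-4-benzyl-3-{[(2R,3R)-7-(benzyloxy)-2-[4-(benzyloxy)-3-methoxyphenyl]-2,3-dihydro-1-benzofuran-3-yl]carbonyl}-1,3-oxazolidin-2-one F5 and its (2S,3S)-acyl diastereomer (4S)-4-benzyl-3-{[(2S,3S)-7-(benzyloxy)-2-[4-(benzyloxy)-3-methoxyphenyl]-2,3-dihydro-1-benzofuran-3-yl]carbonyl}-1,3-oxazolidin-2-one F6, which is set aside.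
- Cleavage of F5 with LiOH/H2O2 (THF/H2O, 0 °C) should return acid 13.

Further compounds
F1 | step 13 | (2R,3S)-7-(benzyloxy)-2-[4-(benzyloxy)-3-methoxyphenyl]-3-{[tert-butyl(diphenyl)silyl]oxymethyl}-2,3-dihydro-1-benzofuran-4-carbaldehyde | COc1cc([C@@H]2Oc3c(OCc4ccccc4)ccc(C=O)c3[C@H]2CO[Si](c4ccccc4)(c4ccccc4)C(C)(C)C)ccc1OCc1ccccc1
F2 | step 12 | (E)-3-[(2R,3S)-7-(benzyloxy)-2-[4-(benzyloxy)-3-methoxyphenyl]-3-{[tert-butyl(diphenyl)silyl]oxymethyl}-2,3-dihydro-1-benzofuran-4-yl]-N-methoxy-N-methylprop-2-enamide | COc1cc([C@@H]2Oc3c(OCc4ccccc4)ccc(/C=C/C(=O)N(C)OC)c3[C@H]2CO[Si](c4ccccc4)(c4ccccc4)C(C)(C)C)ccc1OCc1ccccc1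
F3 | step 7 | racemic methyl 7-(benzyloxy)-2-[4-(benzyloxy)-3-methoxyphenyl]-2,3-dihydro-1-benzofuran-3-carboxylate (cis/trans mixture) | COc1cc(C2Oc3c(OCc4ccccc4)cccc3C2C(=O)OC)ccc1OCc1ccccc1
F4 | step 7 | racemic trans-7-(benzyloxy)-2-[4-(benzyloxy)-3-methoxyphenyl]-2,3-dihydro-1-benzofuran-3-carboxylic acid ((2R,3R) and (2S,3S)) | COc1cc([C@@H]2Oc3c(OCc4ccccc4)cccc3[C@H]2C(=O)O)ccc1OCc1ccccc1.COc1cc([C@H]2Oc3c(OCc4ccccc4)cccc3[C@@H]2C(=O)O)ccc1OCc1ccccc1
F5 | step 7 | (4S)-4-benzyl-3-{[(2R,3R)-7-(benzyloxy)-2-[4-(benzyloxy)-3-methoxyphenyl]-2,3-dihydro-1-benzofuran-3-yl]carbonyl}-1,3-oxazolidin-2-one | COc1cc([C@@H]2Oc3c(OCc4ccccc4)cccc3[C@H]2C(=O)N5[C@@H](Cc6ccccc6)COC5=O)ccc1OCc1ccccc1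
F6 | step 7 | (4S)-4-benzyl-3-{[(2S,3S)-7-(benzyloxy)-2-[4-(benzyloxy)-3-methoxyphenyl]-2,3-dihydro-1-benzofuran-3-yl]carbonyl}-1,3-oxazolidin-2-one | COc1cc([C@H]2Oc3c(OCc4ccccc4)cccc3[C@@H]2C(=O)N5[C@@H](Cc6ccccc6)COC5=O)ccc1OCc1ccccc1
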